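A ratio reads this pair of flasks: the logarithm of the fraction of left-handed substrate left, divided by the logarithm of the fraction of right-handed substrate left. If each substrate reacts in a step first order in it, with the same partner and free catalyst, both logarithms grow by the same running integral of that supply. The ratio then stays at the ratio of the two rate constants, however the supply runs down.

| flask | left-handed substrate | right-handed substrate | partner | free catalyst | remark | time |
|---|---|---|---|---|---|---|
| spring | 0.091 M | 0.091 M | 0.137 M | 0.46 mM | the very flask that is asked about, followed so far |  |
| autumn | 0.091 M | 0.091 M | 0.092 M | 0.46 mM | run made earlier |  |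
| flask | 0.091 M | 0.091 M | 0.137 M | 0.46 mM |  | 12 h |

| run | time / h | left-handed substrate / % | right-handed substrate / % | left-handed product / % |
|---|---|---|---|---|
| spring | 0.417 | 36.5 | 43.9 | 13.0 |
| spring | 0.833 | 36.3 | 43.0 | 13.5 |
| spring | 1.33 | 35.7 | 43.5 | 13.7 |
| spring | 1.50 | 36.3 | 43.0 | 13.5 |
| spring | 2.00 | 35.9 | 43.2 | 13.8 |
| spring | 2.50 | 36.3 | 43.2 | 14.2 |
| autumn | 0.667 | 40.9 | 45.3 | 9.4 |
| autumn | 1.00 | 40.2 | 45.4 | 9.3 |
| autumn | 2.00 | 40.3 | 45.3 | 9.4 |
| autumn | 3.00 | 40.6 | 46.0 | 9.7 |
| autumn | 5.00 | 40.7 | 45.2 | 9.8 |
| autumn | 8.00 | 40.2 | 45.3 | 9.8 |

(scatter of a reading: 0.3 percentage points)

* part of the left-handed substrate and right-handed substrate charged together that has reacted at 12 h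
* excess of left-handed product over right-handed product in the product at 12 h
* excess of right-handed substrate over left-handed substrate among what is left of the two at 12 h

- free catalyst is single-handed; left-handed substrate and right-handed substrate are mirror images of each other, charged as a racemate, each of them at the stated concentration
- reactions considered so far: partner -> decomposed reagent; 2 free catalyst -> spent catalyst B; partner + free catalyst + right-handed substrate -> free catalyst + right-handed product; partner + free catalyst + left-handed substrate -> free catalyst + left-handed product; free catalyst -> spent catalyst A
- an excess is the difference of the two amounts in percent of their sum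
- an excess is below zero if the other one leads

The asked flask is the spring flask followed on to 12 h. Spring and autumn differ in one charge: [partner] is 0.137 M against 0.092 M, a ratio of 1.49. Both are flat from their first readings, and autumn stays flat to 8.00 h. On average spring stands at 36.2% left-handed and 43.3% right-handed substrate, autumn at 40.5% and 45.4%. So spring has converted 20.5% and autumn 14.1%, a ratio of 1.45, nearly that of the partner charges.

The ratio of logarithms does not follow the charge. Spring reads 2.25 as its selectivity factor, the logarithm ratio defined above, and autumn reads 2.18. The two flasks therefore stand at different depths on one curve.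

Carried unchanged to 12 h, the spring plateau reckons to a conversion of 20.5%, a product excess of 34.6% and a substrate excess of 8.93%. The forecast gives 20.7%, 34.7% and 9%, its conversion slightly higher by allowing “a tiny creep from any second-order catalyst-death tail”.

The flask gives 20.8%, 34.2% and 8.95%, inside the forecast's ranges.

    partner → decomposed reagent (k = 0.0497 min⁻¹)
    2 free catalyst → spent catalyst B (k = 149 M⁻¹ min⁻¹)
    partner + free catalyst + right-handed substrate → free catalyst + right-handed product (k = 387 M⁻² min⁻¹)
    partner + free catalyst + left-handed substrate → free catalyst + left-handed product (k = 860 M⁻² min⁻¹)
    free catalyst → spent catalyst A (k = 0.0112 min⁻¹)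

In the flask, partner stands at 0% of its charge at 12.0 h, less than the 72% of left-handed and 86% of right-handed substrate remaining, so partner is the limiting reagent. The largest single effect on the flask's product excess is the shrinking supply of partner: the same run without that shrinkage gives 26.9% against 34.2%. The remaining fractions still return a selectivity factor of 2.22. The flask charged with 0.55 M of partner keeps 25% of its left-handed substrate, from which 2.25 reckons 54.0% of its right-handed substrate, and that flask holds 54%.

The readings are simulated on assumed constants; noise was put on by code.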